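**Retrosynthetic overview**
1. Target 14 ⇐ tert-butyl ester 13 (acidolysis) ⇐ epoxyquinone 12 (site- and face-selective hydride reduction of the C5 ketone).
2. 12 ⇐ phenol 10 in one flask: oxygenative dearomatisation to p-quinone 11, then catalyst-controlled asymmetric epoxidation of the unprotected quinone (sets C1 and C6).
3. 10 ⇐ allylphenol 8 + tert-butyl methacrylate (cross-metathesis); 8 ⇐ 4 (O-allylation, aromatic Claisen, aldehyde reduction).
4. 4 ⇐ 2-bromo-3-hydroxybenzaldehyde 2 + (E)-hept-1-enylboronic acid (Suzuki); 2 ⇐ 3-hydroxybenzaldehyde 1.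
5. Rings: the carbocycle is the benzene ring of 1 throughout; the oxirane is the only ring formed (step 5).

Assumption: the target is taken exactly as drawn, (1S,5R,6S), with the C5 hydroxyl trans to the oxirane oxygen; the pseudoenantiomer of the cinchona catalyst that furnishes (1S,6R)-12 is the one used in step 5.

**Step 1**
Reactants: 1 3-hydroxybenzaldehyde
Product: 2 2-bromo-3-hydroxybenzaldehyde
Conditions: Br2 (1.1 equiv), Fe powder (5 mol %), NaOAc (2 equiv), AcOH, 20 °C; crystallisation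
Reagents that add atoms: bromine BrBr
Why: Electrophilic aromatic bromination; under these acetate-buffered conditions the position between OH and CHO is brominated and 2 crystallises free of the 6-bromo isomer (moderate yield); no stereocentre.

**Step 2**
Reactants: 2 2-bromo-3-hydroxybenzaldehyde; 3 (E)-hept-1-enylboronic acid
Product: 4 2-[(E)-hept-1-enyl]-3-hydroxybenzaldehyde
Conditions: Pd(PPh3)4 (3 mol %), K2CO3 (3 equiv), DME/H2O 4:1, 80 °C
Reagents that add atoms: none
Why: Suzuki–Miyaura coupling; the bromide is activated by the ortho formyl group and the alkenylboronic acid transfers with retention of the (E) geometry.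

**Step 3**
Reactants: 4 2-[(E)-hept-1-enyl]-3-hydroxybenzaldehyde; 5 allyl bromide
Product: 8 6-allyl-2-[(E)-hept-1-enyl]-3-(hydroxymethyl)phenol, via allyl aryl ether 6 (not isolated), via Claisen aldehyde 7 (not isolated)
Conditions: 5 (1.05 equiv), K2CO3 (1.5 equiv), NMP, 60 °C; then 200 °C (sealed), 2 h; then NaBH4 (1 equiv), MeOH, 0 °C
Reagents that add atoms: none
Why: Williamson O-allylation, then aromatic Claisen [3,3] rearrangement to the only free ortho position (the other is blocked by the heptenyl group) with tautomerisation, then chemoselective borohydride reduction of the aldehyde; no stereocentre.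

**Step 4**
Reactants: 8 6-allyl-2-[(E)-hept-1-enyl]-3-(hydroxymethyl)phenol; 9 tert-butyl methacrylate
Product: 10 tert-butyl (E)-4-{3-[(E)-hept-1-enyl]-2-hydroxy-4-(hydroxymethyl)phenyl}-2-methylbut-2-enoate
Conditions: 9 (10 equiv), second-generation Hoveyda–Grubbs catalyst (5 mol %), 1,4-benzoquinone (10 mol %), CH2Cl2, 40 °C
Reagents that add atoms: none
Why: Olefin cross-metathesis; the terminal allyl group reacts while the di-ortho-substituted internal styrenyl alkene is too hindered, and the trisubstituted enoate forms as the thermodynamically favoured (E) isomer.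

**Step 5**
Reactants: 10 tert-butyl (E)-4-{3-[(E)-hept-1-enyl]-2-hydroxy-4-(hydroxymethyl)phenyl}-2-methylbut-2-enoate
Product: 12 tert-butyl (E)-4-{(1S,6R)-3-[(E)-hept-1-enyl]-4-(hydroxymethyl)-2,5-dioxo-7-oxabicyclo[4.1.0]hept-3-en-1-yl}-2-methylbut-2-enoate, via quinone 11 (not isolated)
Conditions: (KSO3)2NO (2.5 equiv), aq KH2PO4, PhMe, O-benzyl-N-(9-anthracenylmethyl)cinchoninium or -cinchonidinium bromide (10 mol %; the pseudoenantiomer that gives the (1S,6R) oxirane), 0 °C; aqueous layer drained; then aq NaOCl (3 equiv), −10 °C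
Reagents that add atoms: potassium nitrosodisulfonate [K+].[K+].[O]N(S(=O)(=O)[O-])S(=O)(=O)[O-]; sodium hypochlorite [Na+].[O-]Cl
Why: Proposed new method: Teuber oxidation (one nitrosodisulfonate radical abstracts the phenolic H, a second adds at the free para carbon, imidodisulfonate is lost) gives p-quinone 11 carrying the new C5 oxygen, and the same chiral ammonium salt then carries hypochlorite as an ion pair to the unsubstituted CH of the less substituted, more electrophilic enone (Weitz–Scheffer addition, enolate closure with loss of chloride), so the cis-fused oxirane forms on one face under catalyst control and sets C1 (S) and C6 (R); the tetrasubstituted heptenyl-bearing alkene is too hindered and electron-rich to compete; closest known reactions are the oxidation of 2,6-disubstituted phenols with (KSO3)2NO and the cinchona phase-transfer epoxidation of 2-alkyl-1,4-naphthoquinones with NaOCl.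

**Step 6**
Reactants: 12 tert-butyl (E)-4-{(1S,6R)-3-[(E)-hept-1-enyl]-4-(hydroxymethyl)-2,5-dioxo-7-oxabicyclo[4.1.0]hept-3-en-1-yl}-2-methylbut-2-enoate
Product: 13 tert-butyl (E)-4-{(1S,5R,6S)-3-[(E)-hept-1-enyl]-5-hydroxy-4-(hydroxymethyl)-2-oxo-7-oxabicyclo[4.1.0]hept-3-en-1-yl}-2-methylbut-2-enoate
Conditions: iBu2AlH (2.3 equiv), THF, −78 °C; aq potassium sodium tartrate (KNaC4H4O6)
Reagents that add atoms: none
Why: Chelation-controlled 1,2-reduction of an α,β-epoxy ketone; the aluminium alkoxide formed from the CH2OH group activates the adjacent, less hindered C5 carbonyl (the C2 carbonyl is flanked by the quaternary oxirane carbon), and hydride is delivered from iBu2AlH bound to the oxirane oxygen, on the epoxide face, so the new OH is trans to the oxirane (5R).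

**Step 7**
Reactants: 13 tert-butyl (E)-4-{(1S,5R,6S)-3-[(E)-hept-1-enyl]-5-hydroxy-4-(hydroxymethyl)-2-oxo-7-oxabicyclo[4.1.0]hept-3-en-1-yl}-2-methylbut-2-enoate
Product: 14 (E)-4-{(1S,5R,6S)-3-[(E)-hept-1-enyl]-5-hydroxy-4-(hydroxymethyl)-2-oxo-7-oxabicyclo[4.1.0]hept-3-en-1-yl}-2-methylbut-2-enoic acid
Conditions: CF3CO2H/CH2Cl2 1:4, 0 °C
Reagents that add atoms: none
Why: Acid-catalysed tert-butyl ester cleavage with loss of isobutene; the α,β-epoxy ketone and the electron-poor allylic alcohol should not ionise under these conditions, so no stereocentre is touched.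

**Compound list**
1 | 3-hydroxybenzaldehyde | O=Cc1cccc(O)c1 | starting material
2 | 2-bromo-3-hydroxybenzaldehyde | O=Cc1cccc(O)c1Br | intermediate
3 | (E)-hept-1-enylboronic acid | CCCCC/C=C/B(O)O | starting material
4 | 2-[(E)-hept-1-enyl]-3-hydroxybenzaldehyde | CCCCC/C=C/c1c(O)cccc1C=O | intermediate
5 | allyl bromide | C=CCBr | starting material
6 | 3-(allyloxy)-2-[(E)-hept-1-enyl]benzaldehyde (allyl aryl ether) | CCCCC/C=C/c1c(OCC=C)cccc1C=O | intermediate
7 | 4-allyl-2-[(E)-hept-1-enyl]-3-hydroxybenzaldehyde (Claisen aldehyde) | CCCCC/C=C/c1c(O)c(CC=C)ccc1C=O | intermediate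
8 | 6-allyl-2-[(E)-hept-1-enyl]-3-(hydroxymethyl)phenol | CCCCC/C=C/c1c(O)c(CC=C)ccc1CO | intermediate
9 | tert-butyl methacrylate | CC(=C)C(=O)OC(C)(C)C | starting material
10 | tert-butyl (E)-4-{3-[(E)-hept-1-enyl]-2-hydroxy-4-(hydroxymethyl)phenyl}-2-methylbut-2-enoate | CCCCC/C=C/c1c(O)c(C/C=C(\C)C(=O)OC(C)(C)C)ccc1CO | intermediate
11 | tert-butyl (E)-4-{5-[(E)-hept-1-enyl]-4-(hydroxymethyl)-3,6-dioxocyclohexa-1,4-dien-1-yl}-2-methylbut-2-enoate (quinone) | CCCCC/C=C/C1=C(CO)C(=O)C=C(C/C=C(\C)C(=O)OC(C)(C)C)C1=O | intermediate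
12 | tert-butyl (E)-4-{(1S,6R)-3-[(E)-hept-1-enyl]-4-(hydroxymethyl)-2,5-dioxo-7-oxabicyclo[4.1.0]hept-3-en-1-yl}-2-methylbut-2-enoate | CCCCC/C=C/C1=C(CO)C(=O)[C@@H]2O[C@]2(C/C=C(\C)C(=O)OC(C)(C)C)C1=O | intermediate
13 | tert-butyl (E)-4-{(1S,5R,6S)-3-[(E)-hept-1-enyl]-5-hydroxy-4-(hydroxymethyl)-2-oxo-7-oxabicyclo[4.1.0]hept-3-en-1-yl}-2-methylbut-2-enoate | CCCCC/C=C/C1=C(CO)[C@@H](O)[C@@H]2O[C@]2(C/C=C(\C)C(=O)OC(C)(C)C)C1=O | intermediate
14 | (E)-4-{(1S,5R,6S)-3-[(E)-hept-1-enyl]-5-hydroxy-4-(hydroxymethyl)-2-oxo-7-oxabicyclo[4.1.0]hept-3-en-1-yl}-2-methylbut-2-enoic acid | CCCCC/C=C/C1=C(CO)[C@@H](O)[C@@H]2O[C@]2(C/C=C(\C)C(=O)O)C1=O | target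

**Totals**
Total step count: 7. Longest linear sequence: 7 (from 1).

**Three steps most likely to fail**

Step 5 (one-flask dearomatisation and asymmetric epoxidation). The free quinone may decompose in the basic biphasic medium, or the enantiomeric excess may stay near the 80–90 % seen for 2-alkylnaphthoquinones; in that case 13 or 14 would need recrystallisation. The fallback sets out from 10 and returns at 12 by way of a ketal-differentiated quinone. Oxidise 10 with PhI(OAc)2 (2.2 equiv) in MeOH at 0 °C to the quinone monoketal tert-butyl (E)-4-{5-[(E)-hept-1-enyl]-4-(hydroxymethyl)-3,3-dimethoxy-6-oxocyclohexa-1,4-dien-1-yl}-2-methylbut-2-enoate F5. Epoxidise it with Ph3COOH, NaN(SiMe3)2 and the appropriate enantiomer of diisopropyl tartrate in PhMe at −50 °C (tartrate-mediated nucleophilic epoxidation) to the epoxy ketal tert-butyl (E)-4-{(1S,6R)-3-[(E)-hept-1-enyl]-4-(hydroxymethyl)-5,5-dimethoxy-2-oxo-7-oxabicyclo[4.1.0]hept-3-en-1-yl}-2-methylbut-2-enoate F6. Hydrolyse the ketal with montmorillonite K10 in wet CH2Cl2 to reach 12.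

Step 6 (facial selectivity of the reduction). If the free CH2OH overrides oxirane-directed delivery, the cis epoxy alcohol will form. The fallback sets out from 12 and returns at 13 by inversion. Reduce 12 with NaBH4 and CeCl3·7H2O in MeOH at −78 °C (hydride anti to the oxirane) to the cis diol tert-butyl (E)-4-{(1S,5S,6S)-3-[(E)-hept-1-enyl]-5-hydroxy-4-(hydroxymethyl)-2-oxo-7-oxabicyclo[4.1.0]hept-3-en-1-yl}-2-methylbut-2-enoate F7. Treat it with 4-nitrobenzoic acid, PPh3 and diisopropyl azodicarboxylate (2.5 equiv each) in THF at 0 °C (double Mitsunobu, inversion at C5) to give the diester tert-butyl (E)-4-{(1S,5R,6S)-3-[(E)-hept-1-enyl]-5-(4-nitrobenzoyloxy)-4-[(4-nitrobenzoyloxy)methyl]-2-oxo-7-oxabicyclo[4.1.0]hept-3-en-1-yl}-2-methylbut-2-enoate F8. Methanolysis with K2CO3 in MeOH at 0 °C gives 13.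

Step 4 (chemoselectivity of the cross-metathesis in the presence of the heptenyl alkene). If the styrenyl alkene is cleaved or scrambled, the enoate is built before the heptenyl group is introduced. The fallback sets out from 2 and returns at 10. Alkylate 2 with 5 (K2CO3, acetone) to 3-(allyloxy)-2-bromobenzaldehyde F1. Heat it neat at 190 °C (Claisen) to 4-allyl-2-bromo-3-hydroxybenzaldehyde F2. Cross-metathesis with 9 under the step 4 conditions gives tert-butyl (E)-4-(3-bromo-4-formyl-2-hydroxyphenyl)-2-methylbut-2-enoate F3. Couple it with 3 at 25 °C (Pd(OAc)2, SPhos, K3PO4, THF/H2O; short reaction time to limit phenoxide oxa-Michael closure onto the α-methyl enoate) to tert-butyl (E)-4-{4-formyl-3-[(E)-hept-1-enyl]-2-hydroxyphenyl}-2-methylbut-2-enoate F4. Reduce the aldehyde with NaBH4 and CeCl3·7H2O in MeOH at −20 °C to 10.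

**Further compounds**
F1 | step 4 | 3-(allyloxy)-2-bromobenzaldehyde | O=Cc1cccc(OCC=C)c1Br
F2 | step 4 | 4-allyl-2-bromo-3-hydroxybenzaldehyde | O=Cc1ccc(CC=C)c(O)c1Br
F3 | step 4 | tert-butyl (E)-4-(3-bromo-4-formyl-2-hydroxyphenyl)-2-methylbut-2-enoate | O=Cc1ccc(C/C=C(\C)C(=O)OC(C)(C)C)c(O)c1Br
F4 | step 4 | tert-butyl (E)-4-{4-formyl-3-[(E)-hept-1-enyl]-2-hydroxyphenyl}-2-methylbut-2-enoate | CCCCC/C=C/c1c(O)c(C/C=C(\C)C(=O)OC(C)(C)C)ccc1C=O
F5 | step 5 | tert-butyl (E)-4-{5-[(E)-hept-1-enyl]-4-(hydroxymethyl)-3,3-dimethoxy-6-oxocyclohexa-1,4-dien-1-yl}-2-methylbut-2-enoate | CCCCC/C=C/C1=C(CO)C(OC)(OC)C=C(C/C=C(\C)C(=O)OC(C)(C)C)C1=O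
F6 | step 5 | tert-butyl (E)-4-{(1S,6R)-3-[(E)-hept-1-enyl]-4-(hydroxymethyl)-5,5-dimethoxy-2-oxo-7-oxabicyclo[4.1.0]hept-3-en-1-yl}-2-methylbut-2-enoate | CCCCC/C=C/C1=C(CO)C(OC)(OC)[C@@H]2O[C@]2(C/C=C(\C)C(=O)OC(C)(C)C)C1=O
F7 | step 6 | tert-butyl (E)-4-{(1S,5S,6S)-3-[(E)-hept-1-enyl]-5-hydroxy-4-(hydroxymethyl)-2-oxo-7-oxabicyclo[4.1.0]hept-3-en-1-yl}-2-methylbut-2-enoate | CCCCC/C=C/C1=C(CO)[C@H](O)[C@@H]2O[C@]2(C/C=C(\C)C(=O)OC(C)(C)C)C1=O
F8 | step 6 | tert-butyl (E)-4-{(1S,5R,6S)-3-[(E)-hept-1-enyl]-5-(4-nitrobenzoyloxy)-4-[(4-nitrobenzoyloxy)methyl]-2-oxo-7-oxabicyclo[4.1.0]hept-3-en-1-yl}-2-methylbut-2-enoate | CCCCC/C=C/C1=C(COC(=O)c3ccc(cc3)[N+](=O)[O-])[C@@H](OC(=O)c4ccc(cc4)[N+](=O)[O-])[C@@H]2O[C@]2(C/C=C(\C)C(=O)OC(C)(C)C)C1=O
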